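The hydroazulene is cut across C1–C5 and C7–C8 in a retro-(4+3) sense (daucane numbering: five-membered ring C1 to C5, seven-membered ring C5 to C10 and back to C1). The step exploits the C4–C5–C6 dioxygenated array next to the C7 methylene: a rhodium carbenoid at C5 carries C4 as its acyl arm and C6=C7 as a siloxyvinyl arm, and C1=C10–C9=C8 is an E,E-diene held by the C2–C3 chain. One cyclopropanation–Cope cascade converts an acyclic 2-siloxyvinyl diazo trienone into the bicycle, closing both rings and fixing quaternary C1. Isopropyl addition, dehydrogenation, directed reduction, epoxidation, hydride opening and vanillate esterification follow.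

Key step: step 7

Remark (numbering): bicyclic compounds carry daucane locants, meaning the 4-isopropyl-1,8-dimethylbicyclo[5.3.0]decane skeleton with C1 (angular methyl), C4 (isopropyl, hydroxyl), C6 (ester oxygen) and C8 (methyl, hydroxyl); acyclic precursors use the same labels for the atoms they become.

Remark (catalyst sense): Rh2(PTAD)4 is dirhodium tetrakis[(1-adamantyl)(phthalimido)acetate] (divalent rhodium); the enantiomer that furnishes (1R)-13 is the one used, and the sense of induction is to be established in a trial run.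

Step 1
Reactants: 1 (E)-but-2-enal (crotonaldehyde); 2 ethyl 2-(triphenylphosphoranylidene)propanoate
Product: 3 ethyl (2E,4E)-2-methylhexa-2,4-dienoate
Conditions: CH2Cl2, rt
Reagents that add atoms: none
Why: Wittig olefination with the stabilised, α-branched ylide gives the E trisubstituted alkene (ester trans to the chain) and leaves the E crotyl double bond as it is, supplying C1 with its methyl, C2, and C8–C10 with the C8 methyl.

Step 2
Reactants: 3 ethyl (2E,4E)-2-methylhexa-2,4-dienoate
Product: 4 (2E,4E)-2-methylhexa-2,4-dien-1-ol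
Conditions: i-Bu2AlH (2.2 equiv), CH2Cl2, −78 to 0 °C
Reagents that add atoms: none
Why: 1,2-Reduction of a conjugated ester by i-Bu2AlH stops at the allylic alcohol and does not touch the diene.

Step 3
Reactants: 4 (2E,4E)-2-methylhexa-2,4-dien-1-ol
Product: 5 (2E,4E)-1-bromo-2-methylhexa-2,4-diene
Conditions: PBr3, Et2O, 0 °C
Reagents that add atoms: phosphorus tribromide, BrP(Br)Br
Why: Bromination of a primary allylic alcohol through its phosphite ester keeps both E alkenes, the conjugated primary bromide being also the thermodynamically favoured allylic isomer, and the crude bromide is used at once.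

Step 4
Reactants: 5 (2E,4E)-1-bromo-2-methylhexa-2,4-diene; 6 pentane-2,4-dione (acetylacetone)
Product: 8 (7E,9E)-7-methylundeca-7,9-diene-2,4-dione, via acetylacetone dianion 7 (not isolated)
Conditions: 6, NaH, THF, 0 °C; n-BuLi, 0 °C; then 5, 0 °C to rt
Reagents that add atoms: none
Why: The 1,3-dianion 7 reacts only at its terminal carbon (γ-alkylation of a β-dicarbonyl dianion), displacing the primary allylic bromide in an SN2 reaction that joins C3 to C2.

Step 5
Reactants: 8 (7E,9E)-7-methylundeca-7,9-diene-2,4-dione
Product: 9 (7E,9E)-3-diazo-7-methylundeca-7,9-diene-2,4-dione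
Conditions: 4-acetamidobenzenesulfonyl azide, Et3N, MeCN, 0 °C to rt
Reagents that add atoms: 4-acetamidobenzenesulfonyl azide, CC(=O)Nc1ccc(S(=O)(=O)N=[N+]=[N-])cc1
Why: Regitz diazo transfer goes to the doubly activated central methylene (the future C5) of a 1,3-diketone.

Step 6
Reactants: 9 (7E,9E)-3-diazo-7-methylundeca-7,9-diene-2,4-dione
Product: 11 (7E,9E)-2-[(tert-butyldimethylsilyl)oxy]-3-diazo-7-methylundeca-1,7,9-trien-4-one, via lithium enolate 10 (not isolated)
Conditions: LiN(SiMe3)2 (1.05 equiv), THF, −78 °C; then t-BuMe2SiOTf, −78 °C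
Reagents that add atoms: tert-butyldimethylsilyl trifluoromethanesulfonate, CC(C)(C)[Si](C)(C)OS(=O)(=O)C(F)(F)F
Why: Kinetic deprotonation by the hindered amide base favours the unhindered acetyl methyl (C7) over the C3 methylene, and O-silylation of enolate 10 gives the 2-siloxyvinyl diazoketone (enol silylation of a 2-diazo-1,3-dicarbonyl compound), which is filtered through base-washed silica and used at once.

Step 7
Reactants: 11 (7E,9E)-2-[(tert-butyldimethylsilyl)oxy]-3-diazo-7-methylundeca-1,7,9-trien-4-one
Product: 13 (3aR,6R)-8-[(tert-butyldimethylsilyl)oxy]-3a,6-dimethyl-3,3a,6,7-tetrahydroazulen-1(2H)-one, via divinylcyclopropane 12 (not isolated)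
Conditions: Rh2(PTAD)4 (1 mol %, the antipode that leads to 13), heptane, slow addition of 11, 0 °C to rt; then 80 °C
Reagents that add atoms: none
Why: Loss of N2 from 11 at Rh2(PTAD)4 gives a donor–acceptor carbenoid at C5 (acyl arm C4, siloxyvinyl arm C6=C7) that adds across the tethered C1=C10 alkene (bonds C5–C1 and C5–C10) to give bicyclo[3.1.0]hexanone 12, whose cis-divinylcyclopropane then rearranges through a boat [3,3] transition state (C7–C8 forms, C5–C10 breaks). The closest known reaction type is the dirhodium-catalysed intramolecular tandem cyclopropanation–Cope rearrangement of vinyldiazo carbonyl compounds bearing a tethered diene, a formal (4+3) cycloaddition. The five-membered ring closes by intramolecular carbene addition over the three-atom C4–C3–C2 tether, and the seven-membered ring closes in the sigmatropic step through the new C7–C8 bond as the cyclopropane opens. C1 is set by the face of the alkene that the chiral catalyst selects and is not touched by the concerted Cope step, whereas C8 follows stereospecifically from the E-propenyl group in the boat (methyl outward, hence trans to the C1 methyl) and is erased in step 10. The step needs reaction at the proximal alkene, a cis relation of the two vinyl groups and enantioface selection: the tether length secures the first, the E geometry of C1=C10 the second (syn addition leaves the propenyl group exo, beside the bridgehead siloxyvinyl group), and only the catalyst can supply the third because 11 has no stereocentre. Since the C1 methyl is forced to lie under the boat, the rearrangement should need warming and not proceed at room temperature.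

Step 8
Reactants: 13 (3aR,6R)-8-[(tert-butyldimethylsilyl)oxy]-3a,6-dimethyl-3,3a,6,7-tetrahydroazulen-1(2H)-one; 14 isopropylmagnesium chloride
Product: 15 (1R,3aR,6R)-8-[(tert-butyldimethylsilyl)oxy]-3a,6-dimethyl-1-(propan-2-yl)-1,2,3,3a,6,7-hexahydroazulen-1-ol
Conditions: 14, anhydrous CeCl3, THF, −78 to 0 °C; aq. NaHCO3 quench
Reagents that add atoms: none
Why: The reagent i-PrCeCl2 made from 14 adds 1,2 to the vinylogous-ester carbonyl C4 without the enolisation or β-hydride reduction that the Grignard reagent alone would risk, and it should approach anti to the pseudo-axial C1 methyl, the other face being flanked only by the flat sp2 C10, so that the isopropyl group ends trans to that methyl (daucane 4R); the acid-labile tertiary allylic alcohol is kept basic and taken on crude.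

Step 9
Reactants: 15 (1R,3aR,6R)-8-[(tert-butyldimethylsilyl)oxy]-3a,6-dimethyl-1-(propan-2-yl)-1,2,3,3a,6,7-hexahydroazulen-1-ol
Product: 16 (1R,4R,5R,8R)-4-hydroxydauc-9-en-6-one
Conditions: Bu4NF, AcOH (1:1), THF, 0 °C to rt
Reagents that add atoms: none
Why: Buffered fluoride cleaves the enol silyl ether to the C6 ketone without acid (no dehydration) or strong base (no retro-aldol), and C5, which stays epimerisable through the enol, should settle with its hydrogen trans to the C1 methyl, where C6 is anti to the isopropyl group and hydrogen-bonded to the C4 hydroxyl.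

Step 10
Reactants: 16 (1R,4R,5R,8R)-4-hydroxydauc-9-en-6-one
Product: 17 (1R,4R,5R)-4-hydroxydauca-7,9-dien-6-one
Conditions: IBX, 4-methoxypyridine N-oxide, DMSO, rt
Reagents that add atoms: none
Why: IBX dehydrogenation of a ketone to its enone can only run toward C7–C8 because C5 has no β-hydrogen, the allylic C8–H is easily lost, and the 4-methoxypyridine N-oxide complex allows room temperature, which spares the tertiary aldol; the C8 stereocentre disappears here.

Step 11
Reactants: 17 (1R,4R,5R)-4-hydroxydauca-7,9-dien-6-one
Product: 18 (1R,4R,5S,6S)-dauca-7,9-diene-4,6-diol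
Conditions: Me4NBH(OAc)3, MeCN/AcOH (1:1), −30 to 0 °C
Reagents that add atoms: none
Why: In this hydroxyl-directed (Saksena–Evans) reduction the C4 alkoxyborohydride delivers hydride within the molecule to the carbonyl face turned toward C1, the face that external hydrides avoid, and so should give the 6S alcohol with the new hydroxyl cis to C5–H, while the reagent is too weak to reduce an unassisted ketone or its conjugated alkene.

Step 12
Reactants: 18 (1R,4R,5S,6S)-dauca-7,9-diene-4,6-diol
Product: 19 (1R,4R,5S,6R,7R,8S)-7,8-epoxydauc-9-ene-4,6-diol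
Conditions: VO(acac)2 (5 mol %), t-BuOOH, 2,6-lutidine, CH2Cl2, 0 °C
Reagents that add atoms: tert-butyl hydroperoxide, CC(C)(C)OO
Why: The hydroxyl-directed epoxidation catalysed by VO(acac)2 takes only the allylic C7=C8 bond of the diene and puts the oxygen on the face of the C6 hydroxyl, as expected for a cyclohept-2-enol, which sets C8.

Step 13
Reactants: 19 (1R,4R,5S,6R,7R,8S)-7,8-epoxydauc-9-ene-4,6-diol
Product: 20 (1R,4R,5S,6S,8R)-dauc-9-ene-4,6,8-triol
Conditions: NaAlH2(OCH2CH2OCH3)2 (excess), THF, 0 °C to rt
Reagents that add atoms: none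
Why: The C6 alkoxyaluminate delivers hydride within the molecule to C7, the nearer and less substituted oxirane carbon (reduction of a 2,3-epoxy alcohol to the 1,3-diol), so the C8–O bond and its configuration are kept and the C9=C10 alkene is not involved.

Step 14
Reactants: 21 vanillic acid (4-hydroxy-3-methoxybenzoic acid)
Product: 23 4-[(tert-butyldimethylsilyl)oxy]-3-methoxybenzoic acid, via bis-silyl derivative 22 (not isolated)
Conditions: t-BuMe2SiCl (2.5 equiv), imidazole, DMF, rt; then AcOH/THF/H2O, rt
Reagents that add atoms: tert-butyldimethylsilyl chloride, CC(C)(C)[Si](C)(C)Cl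
Why: Silylation of both acidic groups and mild aqueous acid, which hydrolyses the much more labile silyl ester of 22 and leaves the aryl silyl ether, is the standard way to mask the phenol of a hydroxybenzoic acid.

Step 15
Reactants: 20 (1R,4R,5S,6S,8R)-dauc-9-ene-4,6,8-triol; 23 4-[(tert-butyldimethylsilyl)oxy]-3-methoxybenzoic acid
Product: 25 (1R,4R,5S,6S,8R)-4,8-dihydroxydauc-9-en-6-yl 4-[(tert-butyldimethylsilyl)oxy]-3-methoxybenzoate, via mixed anhydride 24 (not isolated)
Conditions: 23, 2,4,6-trichlorobenzoyl chloride, Et3N, THF, rt; then 20, DMAP, toluene, rt to 60 °C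
Reagents that add atoms: none
Why: Yamaguchi esterification through mixed anhydride 24 acylates C6, the only secondary hydroxyl, with retention, the tertiary C4 and C8 hydroxyls being too hindered to compete.

Step 16
Reactants: 25 (1R,4R,5S,6S,8R)-4,8-dihydroxydauc-9-en-6-yl 4-[(tert-butyldimethylsilyl)oxy]-3-methoxybenzoate
Product: 26 CNP0243386.4, (1R,4R,5S,6S,8R)-4,8-dihydroxydauc-9-en-6-yl 4-hydroxy-3-methoxybenzoate
Conditions: Bu4NF, AcOH (1:1), THF, 0 °C
Reagents that add atoms: none
Why: Buffered fluoride cleaves the aryl silyl ether quickly and leaves the hindered benzoate ester and the tertiary allylic alcohol untouched.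

Compound list

1 | (E)-but-2-enal (crotonaldehyde) | C/C=C/C=O | starting material
2 | ethyl 2-(triphenylphosphoranylidene)propanoate | CCOC(=O)C(C)=P(c1ccccc1)(c1ccccc1)c1ccccc1 | starting material
3 | ethyl (2E,4E)-2-methylhexa-2,4-dienoate | CCOC(=O)/C(C)=C/C=C/C | intermediate
4 | (2E,4E)-2-methylhexa-2,4-dien-1-ol | OC/C(C)=C/C=C/C | intermediate
5 | (2E,4E)-1-bromo-2-methylhexa-2,4-diene | BrC/C(C)=C/C=C/C | intermediate
6 | pentane-2,4-dione (acetylacetone) | CC(=O)CC(C)=O | starting material
7 | sodium lithium 1,3-dianion of pentane-2,4-dione (not isolated) | [Na+].[Li+].[CH2-]C(=O)[CH-]C(C)=O | intermediate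
8 | (7E,9E)-7-methylundeca-7,9-diene-2,4-dione | CC(=O)CC(=O)CC/C(C)=C/C=C/C | intermediate
9 | (7E,9E)-3-diazo-7-methylundeca-7,9-diene-2,4-dione | CC(=O)C(=[N+]=[N-])C(=O)CC/C(C)=C/C=C/C | intermediate
10 | lithium enolate of 9 on the acetyl side (not isolated) | [Li+].C=C([O-])C(=[N+]=[N-])C(=O)CC/C(C)=C/C=C/C | intermediate
11 | (7E,9E)-2-[(tert-butyldimethylsilyl)oxy]-3-diazo-7-methylundeca-1,7,9-trien-4-one | C=C(O[Si](C)(C)C(C)(C)C)C(=[N+]=[N-])C(=O)CC/C(C)=C/C=C/C | intermediate
12 | (1S,5R,6R)-1-{1-[(tert-butyldimethylsilyl)oxy]ethenyl}-5-methyl-6-[(1E)-prop-1-en-1-yl]bicyclo[3.1.0]hexan-2-one; methyl, siloxyvinyl and propenyl all on the exo face (not isolated) | O=C1CC[C@]2(C)[C@@H](/C=C/C)[C@]12C(=C)O[Si](C)(C)C(C)(C)C | intermediate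
13 | (3aR,6R)-8-[(tert-butyldimethylsilyl)oxy]-3a,6-dimethyl-3,3a,6,7-tetrahydroazulen-1(2H)-one; daucane locants: C4 ketone, C5=C6 enol silyl ether, C9=C10 alkene, 1R, 8R, C8 methyl trans to C1 methyl | O=C1CC[C@]2(C)C=C[C@H](C)CC(O[Si](C)(C)C(C)(C)C)=C12 | intermediate
14 | isopropylmagnesium chloride | CC(C)[Mg]Cl | starting material
15 | (1R,3aR,6R)-8-[(tert-butyldimethylsilyl)oxy]-3a,6-dimethyl-1-(propan-2-yl)-1,2,3,3a,6,7-hexahydroazulen-1-ol; daucane C4 hydroxyl cis and isopropyl trans to the C1 methyl | O[C@@]1(C(C)C)CC[C@]2(C)C=C[C@H](C)CC(O[Si](C)(C)C(C)(C)C)=C12 | intermediate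
16 | (1R,4R,5R,8R)-4-hydroxydauc-9-en-6-one; trans-fused, C5–H trans to the C1 methyl | O=C1C[C@@H](C)C=C[C@@]2(C)CC[C@@](O)(C(C)C)[C@H]12 | intermediate
17 | (1R,4R,5R)-4-hydroxydauca-7,9-dien-6-one | O=C1C=C(C)C=C[C@@]2(C)CC[C@@](O)(C(C)C)[C@H]12 | intermediate
18 | (1R,4R,5S,6S)-dauca-7,9-diene-4,6-diol | O[C@H]1C=C(C)C=C[C@@]2(C)CC[C@@](O)(C(C)C)[C@H]12 | intermediate
19 | (1R,4R,5S,6R,7R,8S)-7,8-epoxydauc-9-ene-4,6-diol; oxirane cis to the C6 hydroxyl | O[C@H]1[C@H]2O[C@@]2(C)C=C[C@@]3(C)CC[C@@](O)(C(C)C)[C@H]13 | intermediate
20 | (1R,4R,5S,6S,8R)-dauc-9-ene-4,6,8-triol | O[C@H]1C[C@@](C)(O)C=C[C@@]2(C)CC[C@@](O)(C(C)C)[C@H]12 | intermediate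
21 | vanillic acid (4-hydroxy-3-methoxybenzoic acid) | COc1cc(C(=O)O)ccc1O | starting material
22 | tert-butyldimethylsilyl 4-[(tert-butyldimethylsilyl)oxy]-3-methoxybenzoate (not isolated) | COc1cc(C(=O)O[Si](C)(C)C(C)(C)C)ccc1O[Si](C)(C)C(C)(C)C | intermediate
23 | 4-[(tert-butyldimethylsilyl)oxy]-3-methoxybenzoic acid | COc1cc(C(=O)O)ccc1O[Si](C)(C)C(C)(C)C | intermediate
24 | 4-[(tert-butyldimethylsilyl)oxy]-3-methoxybenzoic 2,4,6-trichlorobenzoic anhydride (not isolated) | COc1cc(C(=O)OC(=O)c2c(Cl)cc(Cl)cc2Cl)ccc1O[Si](C)(C)C(C)(C)C | intermediate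
25 | (1R,4R,5S,6S,8R)-4,8-dihydroxydauc-9-en-6-yl 4-[(tert-butyldimethylsilyl)oxy]-3-methoxybenzoate | COc1cc(C(=O)O[C@H]2C[C@@](C)(O)C=C[C@@]3(C)CC[C@@](O)(C(C)C)[C@H]23)ccc1O[Si](C)(C)C(C)(C)C | intermediate
26 | CNP0243386.4, (1R,4R,5S,6S,8R)-4,8-dihydroxydauc-9-en-6-yl 4-hydroxy-3-methoxybenzoate | COc1cc(C(=O)O[C@H]2C[C@@](C)(O)C=C[C@@]3(C)CC[C@@](O)(C(C)C)[C@H]23)ccc1O | target

Total step count: 16. Longest linear sequence: 15 steps (steps 1 to 13, then 15 and 16; step 14 is the side branch).

Steps most likely to fail

Step 7. The enantioface discrimination of the chiral dirhodium carboxylate may be weak for a ketone-acceptor carbenoid adding to a trisubstituted alkene, which would lower the optical purity of everything that follows; the Cope stage itself can be driven by heat. The fallback takes optical purity from resolution and not from the catalyst. It sets out from 11 and comes back at 13: the cascade is run with achiral Rh2(OAc)4 in heptane (rt, then 80 °C), which passes through 12 together with its mirror image ent-12 F1 and gives 13 together with its mirror image ent-13 F2. The two enantiomers are separated by preparative chromatography on a chiral stationary phase (supercritical CO2, polysaccharide carbamate column), and the wanted one continues at step 8.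

Step 8. The isopropyl nucleophile may approach C4 from the face of the C1 methyl or without preference (poor or reversed facial selectivity), since the two faces differ only in that methyl against the sp2 C10. The fallback sets C4 by oxygen delivery instead of carbon delivery. It sets out from 13 and comes back at 16: the addition is run as in step 8, and the crude mixture of 15 and its C4 epimer 4-epi-15 F3 is stirred with 1 M HCl in THF. This erases C4 by allylic transposition and desilylation (Stork–Danheiser) and gives the conjugated enone (1R,8R)-dauca-4,9-dien-6-one F4. Alkaline H2O2 in MeOH at 0 °C (Weitz–Scheffer epoxidation) then attacks C4 as a nucleophile, so the same facial bias that misdirected the organometallic now places the C–O bond cis to the C1 methyl and gives the 4,5-epoxy ketone with its oxirane on the face of the C1 methyl, 4,5-epoxydauc-9-en-6-one F5. SmI2 in THF/MeOH at −78 °C cleaves the C5–O bond (reduction of an α,β-epoxy ketone to the β-hydroxy ketone), and protonation at C5 gives 16.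

Step 6. Deprotonation at the C3 methylene may compete with that at the acetyl methyl (poor regioselectivity of enolisation), feeding an isomeric enol silane into the cascade that is hard to remove from the labile product. The fallback changes the order of events so that the diketone is still symmetrical when it is silylated. It sets out from 6 (and uses bromide 5) and comes back at 11: diazo transfer to 6 (4-acetamidobenzenesulfonyl azide, Et3N, MeCN) gives 3-diazopentane-2,4-dione F6. One equivalent of t-BuMe2SiOTf with Et3N (CH2Cl2, 0 °C) gives the mono enol silane 4-[(tert-butyldimethylsilyl)oxy]-3-diazopent-4-en-2-one F7, whose only enolisable position left is the other acetyl methyl. LiN(SiMe3)2 (THF, −78 °C) gives the lithium enolate of F7 F8, and alkylation with 5 (DMPU, −78 to −20 °C; γ-alkylation of the enolate of a 2-diazo-1,3-dicarbonyl compound) gives 11 directly.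

Further compounds

F1 | step 7 | (1R,5S,6S)-1-{1-[(tert-butyldimethylsilyl)oxy]ethenyl}-5-methyl-6-[(1E)-prop-1-en-1-yl]bicyclo[3.1.0]hexan-2-one, ent-12 (not isolated) | O=C1CC[C@@]2(C)[C@H](/C=C/C)[C@@]12C(=C)O[Si](C)(C)C(C)(C)C
F2 | step 7 | (3aS,6S)-8-[(tert-butyldimethylsilyl)oxy]-3a,6-dimethyl-3,3a,6,7-tetrahydroazulen-1(2H)-one, ent-13 | O=C1CC[C@@]2(C)C=C[C@@H](C)CC(O[Si](C)(C)C(C)(C)C)=C12
F3 | step 8 | (1S,3aR,6R)-8-[(tert-butyldimethylsilyl)oxy]-3a,6-dimethyl-1-(propan-2-yl)-1,2,3,3a,6,7-hexahydroazulen-1-ol, 4-epi-15 (not isolated) | O[C@]1(C(C)C)CC[C@]2(C)C=C[C@H](C)CC(O[Si](C)(C)C(C)(C)C)=C12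
F4 | step 8 | (1R,8R)-dauca-4,9-dien-6-one | O=C1C[C@@H](C)C=C[C@@]2(C)CCC(C(C)C)=C12
F5 | step 8 | (1R,8R)-4,5-epoxydauc-9-en-6-one, oxirane cis to the C1 methyl | O=C1C[C@@H](C)C=C[C@@]2(C)CC[C@]3(C(C)C)O[C@]123
F6 | step 6 | 3-diazopentane-2,4-dione | CC(=O)C(=[N+]=[N-])C(C)=O
F7 | step 6 | 4-[(tert-butyldimethylsilyl)oxy]-3-diazopent-4-en-2-one | C=C(O[Si](C)(C)C(C)(C)C)C(=[N+]=[N-])C(C)=O
F8 | step 6 | lithium enolate of F7 (not isolated) | [Li+].C=C([O-])C(=[N+]=[N-])C(=C)O[Si](C)(C)C(C)(C)C
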